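**Plan**

- Retrosynthesis (1-benzoxepine locants): both C–Br bonds are made last from a diol (C-7 with inversion). C-2 comes from the 2-methylidene enol ether of a seven-membered unsaturated lactone, whose acyl C–O bond comes from a (Z)-vinyl iodide and CO, and C-3=C-4 from an aldehyde.
- The cyclohexane (ring A) is cut at C-8–C-9 and C-5a–C-9a. This gives a chain C-5a–C-6–C-7–C-8 (enoate at C-5a, CH2Br at C-8, oxygen on C-7) and an isopropenyl unit (C-9, C-9a and its methyl).
- Enabling feature: C-7 and C-9a lie 1,4 across ring A and both carry a heteroatom. With oxygen in place of bromine at C-7, one SiMe2 atom bridges the C-7 oxygen and C-9a, so ring A is built as a 2-oxa-3-silabicyclo[2.2.2]octane and the silicon is later oxidised off.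
- Forward order: bromoketone, enoate, bromohydrin, silyl ether, radical cascade (oxasilacyclohexane, then ring A), vinyl iodide, Tamao–Fleming unmasking, ring B by carbonylative lactonization, methylenation and hydroboration, double bromination.
- Stereochemistry: C-7 oxygen from a Corey–Bakshi–Shibata reduction; C-9a and C-5a from the silicon bridge in the cascade; C-2 from hydroboration opposite the C-9a methyl; the C-7 bromide by SN2 inversion.

Key step: step 6

Remark: locants in the text are those of the 1-benzoxepine skeleton of the target (O-1, C-2 to C-5, C-5a, C-6 to C-9, C-9a).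
Assumption: chloro(dimethyl)(prop-1-en-2-yl)silane 9 is prepared (step 4) and not bought; the other starting materials are catalogue compounds.

**Route**

Step 1
Reactants: 1 trimethyl(3-methylbut-2-en-1-yl)silane; 2 bromoacetyl bromide
Product: 3 1-bromo-3,3-dimethylpent-4-en-2-one
Conditions: AlCl3 (1.05 equiv), CH2Cl2, −78 °C
Reagents that add atoms: none
Why: Lewis-acid-mediated acylation of an allylsilane (Hosomi–Sakurai-type SE2′ acylation): the acyl bromide attacks the dimethyl-substituted γ-carbon and silicon is lost from the β-silyl cation, which places the gem-dimethyl carbon (future C-6) between the bromomethyl ketone and a vinyl group; no stereocenter is formed.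

Step 2
Reactants: 3 1-bromo-3,3-dimethylpent-4-en-2-one; 4 methyl acrylate
Product: 5 methyl (2E)-6-bromo-4,4-dimethyl-5-oxohex-2-enoate
Conditions: 4 (5 equiv), second-generation Hoveyda–Grubbs catalyst, RuCl2(H2IMes)(=CH-2-iPrO-C6H4) (5 mol %), toluene, 80 °C
Reagents that add atoms: none
Why: Olefin cross-metathesis between a vinyl group on a quaternary carbon (which cannot homodimerize) and an acrylate should give the (E)-enoate, whose ester carbon is the future C-4 and whose β-carbon is the future C-5a.

Step 3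
Reactants: 5 methyl (2E)-6-bromo-4,4-dimethyl-5-oxohex-2-enoate
Product: 6 methyl (2E,5S)-6-bromo-5-hydroxy-4,4-dimethylhex-2-enoate
Conditions: (S)-2-methyl-CBS-oxazaborolidine (15 mol %), BH3·SMe2, THF, −20 °C; MeOH quench
Reagents that add atoms: none
Why: Corey–Bakshi–Shibata reduction: with the tertiary alkyl group as the large and bromomethyl as the small substituent, the (S)-catalyst should give the (5S)-bromohydrin, which sets the oxygen-bearing precursor of C-7 and is the only source of absolute configuration for ring A.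

Step 4
Reactants: 7 isopropenylmagnesium bromide; 8 dichlorodimethylsilane
Product: 9 chloro(dimethyl)(prop-1-en-2-yl)silane
Conditions: 8 (3 equiv), THF, −78 °C to rt; distillation
Reagents that add atoms: none
Why: Substitution at silicon by a Grignard reagent stops after one chloride when Me2SiCl2 is in excess, giving the silyl chloride that carries C-9, C-9a and the C-9a methyl.

Step 5
Reactants: 6 methyl (2E,5S)-6-bromo-5-hydroxy-4,4-dimethylhex-2-enoate; 9 chloro(dimethyl)(prop-1-en-2-yl)silane
Product: 10 methyl (2E,5S)-6-bromo-5-{[dimethyl(prop-1-en-2-yl)silyl]oxy}-4,4-dimethylhex-2-enoate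
Conditions: 9 (1.5 equiv), imidazole (3 equiv), CH2Cl2, 0 °C
Reagents that add atoms: none
Why: Silylation of the secondary alcohol with a chlorosilane and imidazole installs the temporary silicon connection; the mild base should not close the bromohydrin to the epoxide, and no stereocenter is touched.

Step 6
Reactants: 10 methyl (2E,5S)-6-bromo-5-{[dimethyl(prop-1-en-2-yl)silyl]oxy}-4,4-dimethylhex-2-enoate
Product: 11 methyl 2-[(1R,4S,5S)-3,3,4,6,6-pentamethyl-2-oxa-3-silabicyclo[2.2.2]octan-5-yl]acetate
Conditions: Bu3SnH (1.3 equiv) and AIBN (0.15 equiv) by syringe pump, benzene (5 mM), 80 °C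
Reagents that add atoms: none
Why: The tributylstannyl radical abstracts the primary bromine; the C-8 radical attacks the unsubstituted terminus of the silicon-bound isopropenyl group (future C-9) and leaves a tertiary α-silyl radical at future C-9a, which adds to the β-carbon of the enoate (future C-5a), and the resulting α-ester radical is reduced by Bu3SnH. The closest known reaction type is the tin-hydride radical cyclization through a temporary silicon connection (vinylsilyl ethers of β-halo alcohols), followed by a second, conjugate-addition ring closure as in tandem radical cyclizations. Ring closures: 6-endo-trig for the 1-oxa-2-silacyclohexane and 6-exo-trig for the cyclohexane, together a 2-oxa-3-silabicyclo[2.2.2]octane. Stereocontrol: the one-atom SiMe2 bridge can span the C-7 oxygen and C-9a only when both lie on the same face, so the existing C-7 stereocenter fixes C-9a; at C-5a the acetate arm should turn away from the SiMe2 bridge toward the CH2–CH2 bridge, which puts the C-5a hydrogen cis to both heteroatoms. Selectivity needed: 6-endo over 5-exo in the first closure (secured by the methyl group on the silicon-bearing alkene carbon and the long Si–O and Si–C bonds) and cyclization over premature reduction of either radical (secured by slow addition of the stannane at high dilution).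

Step 7
Reactants: 11 methyl 2-[(1R,4S,5S)-3,3,4,6,6-pentamethyl-2-oxa-3-silabicyclo[2.2.2]octan-5-yl]acetate
Product: 12 2-[(1R,4S,5S)-3,3,4,6,6-pentamethyl-2-oxa-3-silabicyclo[2.2.2]octan-5-yl]acetaldehyde
Conditions: i-Bu2AlH (1.1 equiv), CH2Cl2, −78 °C; aqueous KNaC4H4O6
Reagents that add atoms: none
Why: Partial reduction of the methyl ester with i-Bu2AlH at −78 °C stops at the aldehyde through the tetrahedral aluminium hemiacetal; the cyclic silyl ether and the three stereocenters are untouched.

Step 8
Reactants: 12 2-[(1R,4S,5S)-3,3,4,6,6-pentamethyl-2-oxa-3-silabicyclo[2.2.2]octan-5-yl]acetaldehyde; 13 ethyltriphenylphosphonium iodide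
Product: 14 (1R,4S,5S)-5-[(2Z)-3-iodobut-2-en-1-yl]-3,3,4,6,6-pentamethyl-2-oxa-3-silabicyclo[2.2.2]octane
Conditions: 13, n-BuLi, THF, 0 °C; I2, −78 °C; NaN(SiMe3)2, −20 °C; then 12, −78 to −20 °C
Reagents that add atoms: iodine, II
Why: Stork–Zhao-type Wittig olefination with an α-iodo ylide is kinetically Z-selective (iodine cis to the chain), which attaches the future C-3 with its methyl group to C-4 and puts the iodine where the C-2 carbon must later stand cis to C-5.

Step 9
Reactants: 14 (1R,4S,5S)-5-[(2Z)-3-iodobut-2-en-1-yl]-3,3,4,6,6-pentamethyl-2-oxa-3-silabicyclo[2.2.2]octane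
Product: 15 (1S,2S,4R)-2-[(2Z)-3-iodobut-2-en-1-yl]-1,3,3-trimethylcyclohexane-1,4-diol
Conditions: H2O2 (30 %), KF, KHCO3, THF/MeOH, 60 °C
Reagents that add atoms: hydrogen peroxide, OO
Why: Tamao–Fleming oxidation: the fluoride-activated alkoxysilane is attacked by peroxide and the tertiary carbon migrates from silicon to oxygen with retention, so the C-9a hydroxyl appears cis to the C-7 hydroxyl released from the same silicon atom, while the vinyl iodide is inert.

Step 10
Reactants: 15 (1S,2S,4R)-2-[(2Z)-3-iodobut-2-en-1-yl]-1,3,3-trimethylcyclohexane-1,4-diol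
Product: 16 (5aS,7R,9aS)-7-hydroxy-3,6,6,9a-tetramethyl-5a,6,7,8,9,9a-hexahydro-1-benzoxepin-2(5H)-one
Conditions: CO (1 atm), Pd(PPh3)4 (10 mol %), Et3N, MeCN/THF (high dilution), 70 °C
Reagents that add atoms: carbon monoxide, [C-]#[O+]
Why: Palladium-catalyzed carbonylative lactonization: oxidative addition of the vinyl iodide to zerovalent palladium with retention of geometry, CO insertion, and capture of the acylpalladium by the tertiary C-9a hydroxyl (the only hydroxyl within reach) should close ring B as the seven-membered unsaturated lactone.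

Step 11
Reactants: 16 (5aS,7R,9aS)-7-hydroxy-3,6,6,9a-tetramethyl-5a,6,7,8,9,9a-hexahydro-1-benzoxepin-2(5H)-one
Product: 17 (5aS,7R,9aS)-3,6,6,9a-tetramethyl-2-methylidene-2,5,5a,6,7,8,9,9a-octahydro-1-benzoxepin-7-ol
Conditions: Cp2TiMe2 (3 equiv), toluene, 65 °C, dark; used without storage
Reagents that add atoms: dimethyltitanocene, [CH3-].[CH3-].[Ti+4].c1cc[cH-]c1.c1cc[cH-]c1
Why: Petasis methylenation: Cp2Ti=CH2 formed by thermolysis converts the lactone carbonyl into the exocyclic enol ether under non-basic conditions, the free hydroxyl only consuming extra reagent, so that C-2 becomes a prochiral sp2 carbon bearing the future bromomethyl carbon.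

Step 12
Reactants: 17 (5aS,7R,9aS)-3,6,6,9a-tetramethyl-2-methylidene-2,5,5a,6,7,8,9,9a-octahydro-1-benzoxepin-7-ol
Product: 19 (2R,5aS,7R,9aS)-2-(hydroxymethyl)-3,6,6,9a-tetramethyl-2,5,5a,6,7,8,9,9a-octahydro-1-benzoxepin-7-ol, via borane adduct 18 (not isolated)
Conditions: 9-BBN (3 equiv), THF, 0 °C to rt; then NaOH, H2O2, 0 °C
Reagents that add atoms: 9-borabicyclo[3.3.1]nonane, B1C2CCCC1CCC2 (kept only in 18); hydrogen peroxide, OO
Why: Hydroboration–oxidation of the electron-rich exocyclic enol ether puts boron on the terminal carbon and hydrogen on C-2 from the face opposite the pseudo-axial C-9a methyl group (1,3 to C-2 across the ring oxygen), which should set (2R) with the hydroxymethyl group cis to that methyl, while the trisubstituted ring alkene is too hindered for 9-BBN.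

Step 13
Reactants: 19 (2R,5aS,7R,9aS)-2-(hydroxymethyl)-3,6,6,9a-tetramethyl-2,5,5a,6,7,8,9,9a-octahydro-1-benzoxepin-7-ol
Product: 20 palisadin B, (2R,5aS,7S,9aS)-7-bromo-2-(bromomethyl)-3,6,6,9a-tetramethyl-2,5,5a,6,7,8,9,9a-octahydro-1-benzoxepine
Conditions: CBr4, PPh3 (4 equiv each), CH2Cl2, 0 to 40 °C
Reagents that add atoms: carbon tetrabromide, BrC(Br)(Br)Br
Why: Appel reaction: the primary alcohol is substituted directly and the axial C-7 oxyphosphonium ion is displaced by bromide with SN2 inversion to the equatorial (7S) bromide, a displacement next to a quaternary carbon that is known for axial 3-hydroxy-4,4-dimethylcyclohexane units but competes with elimination.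

**Compound list**

1 | trimethyl(3-methylbut-2-en-1-yl)silane | CC(C)=CC[Si](C)(C)C | starting material
2 | bromoacetyl bromide | BrCC(Br)=O | starting material
3 | 1-bromo-3,3-dimethylpent-4-en-2-one | C=CC(C)(C)C(=O)CBr | intermediate
4 | methyl acrylate | COC(=O)C=C | starting material
5 | methyl (2E)-6-bromo-4,4-dimethyl-5-oxohex-2-enoate | COC(=O)/C=C/C(C)(C)C(=O)CBr | intermediate
6 | methyl (2E,5S)-6-bromo-5-hydroxy-4,4-dimethylhex-2-enoate | COC(=O)/C=C/C(C)(C)[C@H](O)CBr | intermediate
7 | isopropenylmagnesium bromide | C=C(C)[Mg]Br | starting material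
8 | dichlorodimethylsilane | C[Si](C)(Cl)Cl | starting material
9 | chloro(dimethyl)(prop-1-en-2-yl)silane | C=C(C)[Si](C)(C)Cl | intermediate
10 | methyl (2E,5S)-6-bromo-5-{[dimethyl(prop-1-en-2-yl)silyl]oxy}-4,4-dimethylhex-2-enoate | COC(=O)/C=C/C(C)(C)[C@H](O[Si](C)(C)C(C)=C)CBr | intermediate
11 | methyl 2-[(1R,4S,5S)-3,3,4,6,6-pentamethyl-2-oxa-3-silabicyclo[2.2.2]octan-5-yl]acetate | COC(=O)C[C@H]1C(C)(C)[C@H]2CC[C@]1(C)[Si](C)(C)O2 | intermediate
12 | 2-[(1R,4S,5S)-3,3,4,6,6-pentamethyl-2-oxa-3-silabicyclo[2.2.2]octan-5-yl]acetaldehyde | O=CC[C@H]1C(C)(C)[C@H]2CC[C@]1(C)[Si](C)(C)O2 | intermediate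
13 | ethyltriphenylphosphonium iodide | CC[P+](c1ccccc1)(c1ccccc1)c1ccccc1.[I-] | starting material
14 | (1R,4S,5S)-5-[(2Z)-3-iodobut-2-en-1-yl]-3,3,4,6,6-pentamethyl-2-oxa-3-silabicyclo[2.2.2]octane | C/C(I)=C/C[C@H]1C(C)(C)[C@H]2CC[C@]1(C)[Si](C)(C)O2 | intermediate
15 | (1S,2S,4R)-2-[(2Z)-3-iodobut-2-en-1-yl]-1,3,3-trimethylcyclohexane-1,4-diol | C/C(I)=C/C[C@H]1C(C)(C)[C@H](O)CC[C@]1(C)O | intermediate
16 | (5aS,7R,9aS)-7-hydroxy-3,6,6,9a-tetramethyl-5a,6,7,8,9,9a-hexahydro-1-benzoxepin-2(5H)-one | CC1=CC[C@H]2C(C)(C)[C@H](O)CC[C@]2(C)OC1=O | intermediate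
17 | (5aS,7R,9aS)-3,6,6,9a-tetramethyl-2-methylidene-2,5,5a,6,7,8,9,9a-octahydro-1-benzoxepin-7-ol | CC1=CC[C@H]2C(C)(C)[C@H](O)CC[C@]2(C)OC1=C | intermediate
18 | (2S,5aS,7R,9aS)-2-[(9-borabicyclo[3.3.1]nonan-9-yl)methyl]-3,6,6,9a-tetramethyl-2,5,5a,6,7,8,9,9a-octahydro-1-benzoxepin-7-ol (same spatial arrangement at C-2 as in 19) | CC1=CC[C@H]2C(C)(C)[C@H](O)CC[C@]2(C)O[C@H]1CB1C2CCCC1CCC2 | intermediate (not isolated)
19 | (2R,5aS,7R,9aS)-2-(hydroxymethyl)-3,6,6,9a-tetramethyl-2,5,5a,6,7,8,9,9a-octahydro-1-benzoxepin-7-ol | CC1=CC[C@H]2C(C)(C)[C@H](O)CC[C@]2(C)O[C@H]1CO | intermediate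
20 | palisadin B, (2R,5aS,7S,9aS)-7-bromo-2-(bromomethyl)-3,6,6,9a-tetramethyl-2,5,5a,6,7,8,9,9a-octahydro-1-benzoxepine | CC1=CC[C@H]2C(C)(C)[C@@H](Br)CC[C@]2(C)O[C@H]1CBr | target

**Step count and risks**

Total step count: 13. Longest linear sequence: 12 steps (steps 1 to 3 and 5 to 13, from 1); step 4 is a one-step side branch.

Steps most likely to fail:

1. Step 6. The primary or the α-silyl radical may be reduced before it cyclizes, the first closure may go 5-exo, or the second closure may be too slow because it needs a boat-like bicyclo[2.2.2] transition state. Fallback from 6, back at 15 (steps 5 to 9 are bypassed and the two ring bonds are made in separate operations). Keck allylation of 6 with CH2=C(CH3)CH2SnBu3 (AIBN, benzene, 80 °C) forms the C-8–C-9 bond and gives methyl (2E,5R)-5-hydroxy-4,4,8-trimethylnona-2,8-dienoate F1 (same spatial arrangement at the carbinol carbon; the descriptor changes with the priorities). Ozonolysis of the 1,1-disubstituted alkene only (O3, CH2Cl2/MeOH, −78 °C; Me2S) gives methyl (2E,5R)-5-hydroxy-4,4-dimethyl-8-oxonon-2-enoate F2. SmI2 in THF/MeOH at −78 °C then closes the C-5a–C-9a bond by ketyl–olefin cyclization to methyl 2-[(1S,3R,6S)-3,6-dihydroxy-2,2,6-trimethylcyclohexyl]acetate F3. Here the samarium alkoxide of the free hydroxyl bound to the ketyl samarium is expected to hold the two oxygens cis, as the silicon bridge does, and the usual anti preference of ketyl–enoate closures should place the acetate arm trans to the new hydroxyl. i-Bu2AlH at −78 °C gives the lactol (3aS,5R,7aS)-4,4,7a-trimethyloctahydro-1-benzofuran-2,5-diol F4, and olefination of F4 with an excess of the ylide of step 8 returns to the route at 15.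

2. Step 10. Capture of the acylpalladium by the hindered tertiary hydroxyl may be too slow, so that intermolecular esterification or reduction of the acyl complex takes over. Fallback from 12, back at 16: ring B is closed through its C=C bond instead of its acyl C–O bond. Wittig methylenation of 12 (Ph3P=CH2, THF) gives (1R,4S,5S)-3,3,4,6,6-pentamethyl-5-(prop-2-en-1-yl)-2-oxa-3-silabicyclo[2.2.2]octane F5. Tamao–Fleming oxidation as in step 9 gives (1S,2S,4R)-1,3,3-trimethyl-2-(prop-2-en-1-yl)cyclohexane-1,4-diol F6. TBSOTf and 2,6-lutidine at −78 °C should silylate the secondary hydroxyl only and give (1S,2S,4R)-4-{[tert-butyl(dimethyl)silyl]oxy}-1,3,3-trimethyl-2-(prop-2-en-1-yl)cyclohexan-1-ol F7. Deprotonation with NaN(SiMe3)2 and acylation with methacryloyl chloride give (1S,2S,4R)-4-{[tert-butyl(dimethyl)silyl]oxy}-1,3,3-trimethyl-2-(prop-2-en-1-yl)cyclohexyl 2-methylprop-2-enoate F8. Ring-closing metathesis (second-generation Grubbs catalyst, RuCl2(H2IMes)(PCy3)(=CHPh), toluene, 80 °C) gives (5aS,7R,9aS)-7-{[tert-butyl(dimethyl)silyl]oxy}-3,6,6,9a-tetramethyl-5a,6,7,8,9,9a-hexahydro-1-benzoxepin-2(5H)-one F9, and Bu4NF returns to the route at 16.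

3. Step 13. E2 elimination or a 1,2-methyl shift from the axial oxyphosphonium ion at the neopentyl-type C-7 may outrun SN2 displacement. Fallback from 19, back at 20: the two brominations are separated and the C-7 substitution is taken out of the phosphorus chemistry. CBr4/PPh3 (1.2 equiv, 0 °C) should brominate the primary alcohol only and give (2R,5aS,7R,9aS)-2-(bromomethyl)-3,6,6,9a-tetramethyl-2,5,5a,6,7,8,9,9a-octahydro-1-benzoxepin-7-ol F10. Tf2O and pyridine at −40 °C give the isolated sulfonate (2R,5aS,7R,9aS)-2-(bromomethyl)-3,6,6,9a-tetramethyl-2,5,5a,6,7,8,9,9a-octahydro-1-benzoxepin-7-yl trifluoromethanesulfonate F11, which is displaced with inversion by soluble bromide (Bu4NBr, toluene, 0 °C) to give 20.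

Further compounds
F1 | step 6 | methyl (2E,5R)-5-hydroxy-4,4,8-trimethylnona-2,8-dienoate | COC(=O)/C=C/C(C)(C)[C@H](O)CCC(C)=C
F2 | step 6 | methyl (2E,5R)-5-hydroxy-4,4-dimethyl-8-oxonon-2-enoate | COC(=O)/C=C/C(C)(C)[C@H](O)CCC(C)=O
F3 | step 6 | methyl 2-[(1S,3R,6S)-3,6-dihydroxy-2,2,6-trimethylcyclohexyl]acetate | COC(=O)C[C@H]1C(C)(C)[C@H](O)CC[C@]1(C)O
F4 | step 6 | (3aS,5R,7aS)-4,4,7a-trimethyloctahydro-1-benzofuran-2,5-diol (anomer mixture) | OC1C[C@H]2C(C)(C)[C@H](O)CC[C@]2(C)O1
F5 | step 10 | (1R,4S,5S)-3,3,4,6,6-pentamethyl-5-(prop-2-en-1-yl)-2-oxa-3-silabicyclo[2.2.2]octane | C=CC[C@H]1C(C)(C)[C@H]2CC[C@]1(C)[Si](C)(C)O2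
F6 | step 10 | (1S,2S,4R)-1,3,3-trimethyl-2-(prop-2-en-1-yl)cyclohexane-1,4-diol | C=CC[C@H]1C(C)(C)[C@H](O)CC[C@]1(C)O
F7 | step 10 | (1S,2S,4R)-4-{[tert-butyl(dimethyl)silyl]oxy}-1,3,3-trimethyl-2-(prop-2-en-1-yl)cyclohexan-1-ol | C=CC[C@H]1C(C)(C)[C@H](O[Si](C)(C)C(C)(C)C)CC[C@]1(C)O
F8 | step 10 | (1S,2S,4R)-4-{[tert-butyl(dimethyl)silyl]oxy}-1,3,3-trimethyl-2-(prop-2-en-1-yl)cyclohexyl 2-methylprop-2-enoate | C=CC[C@H]1C(C)(C)[C@H](O[Si](C)(C)C(C)(C)C)CC[C@]1(C)OC(=O)C(C)=C
F9 | step 10 | (5aS,7R,9aS)-7-{[tert-butyl(dimethyl)silyl]oxy}-3,6,6,9a-tetramethyl-5a,6,7,8,9,9a-hexahydro-1-benzoxepin-2(5H)-one | CC1=CC[C@H]2C(C)(C)[C@H](O[Si](C)(C)C(C)(C)C)CC[C@]2(C)OC1=O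
F10 | step 13 | (2R,5aS,7R,9aS)-2-(bromomethyl)-3,6,6,9a-tetramethyl-2,5,5a,6,7,8,9,9a-octahydro-1-benzoxepin-7-ol | CC1=CC[C@H]2C(C)(C)[C@H](O)CC[C@]2(C)O[C@H]1CBr
F11 | step 13 | (2R,5aS,7R,9aS)-2-(bromomethyl)-3,6,6,9a-tetramethyl-2,5,5a,6,7,8,9,9a-octahydro-1-benzoxepin-7-yl trifluoromethanesulfonate | CC1=CC[C@H]2C(C)(C)[C@H](OS(=O)(=O)C(F)(F)F)CC[C@]2(C)O[C@H]1CBr
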